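## Retrosynthetic overview

1. Feature: in the 2-methoxy-6-alkyl-1,4-benzoquinone ring, the carbonyl C1=O lies between the C2–OMe carbon and the C6–alkyl carbon. Removing that oxygen leaves a benzene ring in which OH (the old C4=O), OMe and the CH2CH(OAc)C13H27 chain are mutually meta (phenol 19).
2. 19 ⇒ 3-substituted cyclobutenone 11 + methoxyacetylene 14 by a cyclobutenone/ynol ether benzannulation. The ketone oxygen of 11 becomes the phenol OH, the two alkyne carbons enter between C=O and the vinylic α-CH, and the side chain stays on the old C3.
3. 11 ⇒ terminal alkyne 7 + dichloroketene ([2+2], then zinc dechlorination); 14 ⇒ chloroacetaldehyde dimethyl acetal 12.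
4. 7 ⇒ (R)-epichlorohydrin 1 (source of the stereocentre, whose C–O bond is never broken) + dodecyl Grignard 2 + acetylide 5.
5. Ring order: oxirane (step 1, opened in step 2), cyclobutenone (step 4), benzene ring (step 7), oxidised to the quinone (step 8).

Key step: step 7

Remark: the (R) stereocentre is taken from commercial (R)-epichlorohydrin instead of being set by catalysis, so enantiopurity is not a variable of the route. Methoxyacetylene is volatile and is prepared and used fresh.

## Route

Step 1
Reactants: 1 (R)-epichlorohydrin; 2 dodecylmagnesium bromide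
Product: 4 (R)-2-tridecyloxirane, via (R)-1-chloropentadecan-2-ol 3 (not isolated)
Conditions: 2 (1.1 equiv), CuI (10 mol%), THF, −40 → 0 °C; then 5 M NaOH (aq), rt
Reagents that add atoms: none
Why: Copper-catalysed Grignard opening of the epoxide at its unsubstituted CH2 (faster than SN2 at C–Cl at low temperature) gives the chlorohydrin, which closes by intramolecular Williamson etherification under NaOH; the C–O bond at the stereocentre is never broken, so (R)-1 should give (R)-4.

Step 2
Reactants: 4 (R)-2-tridecyloxirane; 5 lithium acetylide–ethylenediamine complex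
Product: 6 (R)-heptadec-1-yn-4-ol
Conditions: 5 (2 equiv), DMSO, 0 °C → rt; H2O quench
Reagents that add atoms: none
Why: SN2 opening of a terminal epoxide by lithium acetylide at the less hindered CH2 in DMSO is a standard route to homopropargylic alcohols and leaves the carbinol stereocentre untouched.

Step 3
Reactants: 6 (R)-heptadec-1-yn-4-ol
Product: 7 (R)-heptadec-1-yn-4-yl acetate
Conditions: Ac2O, pyridine, DMAP (cat.), CH2Cl2, 0 °C → rt
Reagents that add atoms: acetic anhydride, CC(=O)OC(C)=O
Why: DMAP-catalysed acylation of a secondary alcohol installs the acetate of the target early, with retention because only the O–H bond reacts.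

Step 4
Reactants: 7 (R)-heptadec-1-yn-4-yl acetate; 8 trichloroacetyl chloride
Product: 10 (R)-1-(4,4-dichloro-3-oxocyclobut-1-en-1-yl)pentadecan-2-yl acetate, via dichloroketene 9 (not isolated)
Conditions: 8 (2 equiv), Zn–Cu couple, Et2O/DME, rt
Reagents that add atoms: none
Why: Dichloroketene generated by zinc dechlorination of 8 undergoes the known [2+2] cycloaddition with a terminal alkyne, the terminal alkyne carbon bonding to the ketene carbonyl carbon to give the 3-alkyl-4,4-dichlorocyclobutenone; DME ties up ZnCl2 and the acetate is a spectator.

Step 5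
Reactants: 10 (R)-1-(4,4-dichloro-3-oxocyclobut-1-en-1-yl)pentadecan-2-yl acetate
Product: 11 (R)-1-(3-oxocyclobut-1-en-1-yl)pentadecan-2-yl acetate
Conditions: Zn dust, AcOH, TMEDA, EtOH, 0 °C → rt
Reagents that add atoms: none
Why: Zinc reduction of the α,α-dichloro ketone through zinc enolates, buffered by TMEDA/AcOH, is the established dechlorination of 3-alkyl-4,4-dichlorocyclobutenones and is mild enough for the ester, the enone and the remote stereocentre.

Step 6
Reactants: 12 chloroacetaldehyde dimethyl acetal
Product: 14 methoxyacetylene, via sodium methoxyacetylide 13 (not isolated)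
Conditions: NaNH2 (3 equiv), liq. NH3, −33 °C; evaporate NH3; cold sat. aq. NaCl, distil into a cold trap
Reagents that add atoms: none
Why: Sodium amide effects a double elimination (HCl to the ketene acetal, then MeOH) and deprotonates the resulting ynol ether to its sodium acetylide; cold aqueous protonation then releases the volatile alkyne for distillation.

Step 7
Reactants: 11 (R)-1-(3-oxocyclobut-1-en-1-yl)pentadecan-2-yl acetate; 14 methoxyacetylene
Product: 19 (R)-1-(3-hydroxy-5-methoxyphenyl)pentadecan-2-yl acetate, via vinylketene 15 (not isolated), via 4-vinylcyclobutenone 16 (not isolated), via dienylketene 17 (not isolated), via cyclohexa-2,4-dienone 18 (not isolated)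
Conditions: 14 (3 equiv), toluene, 80 °C, sealed tube
Reagents that add atoms: none
Why: Thermal 4π-electrocyclic opening of 11 (carbonyl carbon–CH2 bond) gives vinylketene 15, whose ketene C=C adds methoxyacetylene in a [2+2] cycloaddition to give 16; a second 4π opening gives dienylketene 17, which closes the benzene ring by a thermal disrotatory 6π-electrocyclisation between the ketene carbon and the terminal CH2, and dienone 18 tautomerises to phenol 19. The closest known reaction type is the Danheiser benzannulation of 3-alkylcyclobutenones with alkoxyacetylenes to 5-alkylresorcinol monoethers, applied here to a substrate carrying a remote acetoxy group. Net, the two alkyne carbons are inserted between the carbonyl carbon and the vinylic α-carbon of the cyclobutenone (two new C–C bonds), and the six-membered ring is closed by the electrocyclisation that re-forms the bond from the old carbonyl carbon to the old ring CH2. No stereocentre is created: the sp3 ring carbon of 16 is transient and is erased on ring opening, and the acetoxy carbinol carbon is separated from the reacting π system by a CH2 and meets neither acid nor base. The selectivity needed is the orientation of the ketene–alkyne cycloaddition, and it is secured by the polarisation of the ynol ether, whose nucleophilic unsubstituted carbon bonds to the electrophilic ketene carbonyl carbon, so that OMe ends meta to OH and the side chain meta to both. An excess of the volatile alkyne in a closed vessel should keep the vinylketene from dimerising or acylating the product phenol.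

Step 8
Reactants: 19 (R)-1-(3-hydroxy-5-methoxyphenyl)pentadecan-2-yl acetate
Product: 20 (R)-1-(5-methoxy-3,6-dioxocyclohexa-1,4-dien-1-yl)pentadecan-2-yl acetate
Conditions: (KSO3)2NO (2.5 equiv), aq. KH2PO4, acetone/H2O, rt
Reagents that add atoms: Fremy's salt (potassium nitrosodisulfonate), [K+].[K+].[O]N(S(=O)(=O)[O-])S(=O)(=O)[O-]
Why: In the Teuber oxidation one nitroxyl radical abstracts the phenolic hydrogen and a second couples at the free para carbon (the position between C–OMe and C–alkyl), and collapse of the adduct gives the p-quinone with the new carbonyl exactly where the target has it; the buffered near-neutral medium should spare the acetate and the stereocentre.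

## Compound list

1 | (R)-epichlorohydrin, (R)-2-(chloromethyl)oxirane | ClC[C@H]1CO1 | starting material
2 | dodecylmagnesium bromide | CCCCCCCCCCCC[Mg]Br | starting material
3 | (R)-1-chloropentadecan-2-ol | CCCCCCCCCCCCC[C@H](CCl)O | intermediate
4 | (R)-2-tridecyloxirane | CCCCCCCCCCCCC[C@@H]1CO1 | intermediate
5 | lithium acetylide–ethylenediamine complex | [Li+].[C-]#C.NCCN | starting material
6 | (R)-heptadec-1-yn-4-ol | CCCCCCCCCCCCC[C@H](CC#C)O | intermediate
7 | (R)-heptadec-1-yn-4-yl acetate | CCCCCCCCCCCCC[C@H](CC#C)OC(C)=O | intermediate
8 | trichloroacetyl chloride | ClC(Cl)(Cl)C(Cl)=O | starting material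
9 | dichloroketene | ClC(Cl)=C=O | intermediate
10 | (R)-1-(4,4-dichloro-3-oxocyclobut-1-en-1-yl)pentadecan-2-yl acetate | CCCCCCCCCCCCC[C@H](CC1=CC(=O)C1(Cl)Cl)OC(C)=O | intermediate
11 | (R)-1-(3-oxocyclobut-1-en-1-yl)pentadecan-2-yl acetate | CCCCCCCCCCCCC[C@H](CC1=CC(=O)C1)OC(C)=O | intermediate
12 | chloroacetaldehyde dimethyl acetal | COC(CCl)OC | starting material
13 | sodium methoxyacetylide | [Na+].[C-]#COC | intermediate
14 | methoxyacetylene | COC#C | intermediate
15 | vinylketene, (R)-1-(4-oxobuta-1,3-dien-2-yl)pentadecan-2-yl acetate | CCCCCCCCCCCCC[C@H](CC(=C)C=C=O)OC(C)=O | intermediate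
16 | 4-vinylcyclobutenone, (2R)-1-[1-(2-methoxy-4-oxocyclobut-2-en-1-yl)ethenyl]pentadecan-2-yl acetate (ring CH as both epimers) | CCCCCCCCCCCCC[C@H](CC(=C)C1C(OC)=CC1=O)OC(C)=O | intermediate
17 | dienylketene, (2R)-1-[(3E)-4-methoxy-6-oxohexa-1,3,5-trien-2-yl]pentadecan-2-yl acetate (ketene and vinyl arms cis on the central C=C) | CCCCCCCCCCCCC[C@H](CC(=C)/C=C(OC)\C=C=O)OC(C)=O | intermediate
18 | cyclohexa-2,4-dienone, (R)-1-(3-methoxy-5-oxocyclohexa-1,3-dien-1-yl)pentadecan-2-yl acetate | CCCCCCCCCCCCC[C@H](CC1=CC(OC)=CC(=O)C1)OC(C)=O | intermediate
19 | (R)-1-(3-hydroxy-5-methoxyphenyl)pentadecan-2-yl acetate | CCCCCCCCCCCCC[C@H](Cc1cc(O)cc(OC)c1)OC(C)=O | intermediate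
20 | (R)-1-(5-methoxy-3,6-dioxocyclohexa-1,4-dien-1-yl)pentadecan-2-yl acetate | CCCCCCCCCCCCC[C@H](CC1=CC(=O)C=C(OC)C1=O)OC(C)=O | target

## Step count

Total steps: 8. Longest linear sequence: 7 (steps 1, 2, 3, 4, 5, 7, 8); step 6 is the one-step side branch to the alkyne.

## Steps most likely to fail

**Step 7 (benzannulation).** The vinylketene may dimerise or acylate the phenol as it forms, giving an aryl ester that cannot be cleaved with strong base in the presence of the acetate. The volatile ynol ether may also polymerise before it intercepts the ketene. The fallback abandons the pericyclic ring construction and attaches a preformed arene to the same chiral epoxide. It sets out from epoxide 4 and returns at phenol 19. Commercial 3-bromo-5-methoxyphenol is benzylated (BnBr, K2CO3, DMF) to 1-(benzyloxy)-3-bromo-5-methoxybenzene F1. Magnesium in THF converts this to [3-(benzyloxy)-5-methoxyphenyl]magnesium bromide F2. Under CuI catalysis F2 opens 4 at its CH2 to give (R)-1-[3-(benzyloxy)-5-methoxyphenyl]pentadecan-2-ol F3. Acetylation (Ac2O, pyridine, DMAP) gives (R)-1-[3-(benzyloxy)-5-methoxyphenyl]pentadecan-2-yl acetate F4. Hydrogenolysis of the benzyl ether (H2, Pd/C, EtOAc) then gives 19; the homobenzylic acetate is not cleaved.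

**Step 4 (dichloroketene cycloaddition).** Dichloroketene may oligomerise faster than it adds to a monosubstituted, functionalised alkyne. Zinc chloride may also promote chloride migration in the product to the isomeric 2,4-dichlorocyclobutenone, which would complicate step 5. The fallback replaces the ketene by a keteniminium ion and needs no dechlorination. It sets out from alkyne 7 and returns at cyclobutenone 11, bypassing 10 and step 5. N,N-Dimethylacetamide, Tf2O and 2,4,6-collidine in 1,2-dichloroethane generate N,N-dimethylketeniminium triflate F5. At reflux F5 adds to the terminal alkyne of 7 with the same orientation to give N-{3-[(2R)-2-acetoxypentadecyl]cyclobut-2-en-1-ylidene}-N-methylmethanaminium triflate F6. Hydrolysis with aqueous NaHCO3 gives 11.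

**Step 8 (phenol to quinone).** Oxidation may start at an ortho position and lead to an o-quinone. The lipophilic phenol may react slowly in the aqueous medium, so that the quinone is exposed for long periods and degrades. The fallback changes from the one-step radical oxidation to a two-electron oxidation through a quinone monoketal. It sets out from phenol 19 and returns at target 20. PhI(OAc)2 (2.2 equiv) in MeOH at 0 °C should methoxylate the para position twice to give (R)-1-(5,6,6-trimethoxy-3-oxocyclohexa-1,4-dien-1-yl)pentadecan-2-yl acetate F7. Mild hydrolysis of the ketal (aqueous oxalic acid, acetone, rt) then releases 20 without touching the acetate.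

## Further compounds

F1 | step 7 | 1-(benzyloxy)-3-bromo-5-methoxybenzene | COc1cc(Br)cc(OCc2ccccc2)c1
F2 | step 7 | [3-(benzyloxy)-5-methoxyphenyl]magnesium bromide | COc1cc([Mg]Br)cc(OCc2ccccc2)c1
F3 | step 7 | (R)-1-[3-(benzyloxy)-5-methoxyphenyl]pentadecan-2-ol | CCCCCCCCCCCCC[C@H](Cc1cc(OC)cc(OCc2ccccc2)c1)O
F4 | step 7 | (R)-1-[3-(benzyloxy)-5-methoxyphenyl]pentadecan-2-yl acetate | CCCCCCCCCCCCC[C@H](Cc1cc(OC)cc(OCc2ccccc2)c1)OC(C)=O
F5 | step 4 | N,N-dimethylketeniminium triflate | C=C=[N+](C)C.[O-]S(=O)(=O)C(F)(F)F
F6 | step 4 | N-{3-[(2R)-2-acetoxypentadecyl]cyclobut-2-en-1-ylidene}-N-methylmethanaminium triflate | CCCCCCCCCCCCC[C@H](CC1=CC(=[N+](C)C)C1)OC(C)=O.[O-]S(=O)(=O)C(F)(F)F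
F7 | step 8 | (R)-1-(5,6,6-trimethoxy-3-oxocyclohexa-1,4-dien-1-yl)pentadecan-2-yl acetate | CCCCCCCCCCCCC[C@H](CC1=CC(=O)C=C(OC)C1(OC)OC)OC(C)=O
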